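**Retrosynthetic overview**
- The target is a genkwanin half (benzo ring A, pyrone ring C, 4-hydroxyphenyl ring B). It is bonded from C3 of ring C to C3 of phenol ring F, the aryl ring of the apigenin half (benzo ring D, pyrone ring E). The last step is one BCl3 operation that frees five phenols and keeps the 7-OMe.
- Key disconnection: C1 of ring F to C2 of ring E. This bond is made in the same operation as C2–C3 and O1–C2, so all of ring E arises when an aryl bromide (fragment 1) meets an acyclic 2-acetylaryl formate (fragment 2).
- Enabling feature: C2 of ring E is a carboxyl-level carbon bonded to both O1 (on ring D) and C1 of ring F. Ring E is therefore the dehydrated 1,3-diketone that results from the acyl shift of a ring F benzoate sitting on O1. C2 can travel as the formyl carbon on O1 of a phloroacetophenone, whose acetyl CH3 becomes C3.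
- Fragment 1: the C3(ring C)–C3(ring F) bond comes from Suzuki–Miyaura coupling of a 3-iodoflavone. Ring C comes from 6-endo-dig iodocyclisation of a symmetrical 2,4,6-trimethoxyphenyl ynone.
- Order of ring formation: ring C (step 3), then ring E (step 8). Rings A, B, D and F are bought.

Key step: step 8

Assumption: the axis between C3 of ring C and C3 of ring F carries no descriptor in the target, so it is treated as configurationally undefined. The target has no stereocentre.

Step 1
Reactants: 1 1-(benzyloxy)-4-ethynylbenzene; 2 2,4,6-trimethoxybenzaldehyde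
Product: 4 racemic 3-[4-(benzyloxy)phenyl]-1-(2,4,6-trimethoxyphenyl)prop-2-yn-1-ol, via lithium acetylide 3 (not isolated)
Conditions: n-BuLi (1.05 equiv), THF, −78 °C; then 2, −78 → 0 °C; H2O quench
Reagents that add atoms: none
Why: 1,2-addition of a lithium acetylide to a non-enolisable aldehyde; the carbinol centre forms as a racemate and is erased in step 2.

Step 2
Reactants: 4 racemic propargylic alcohol
Product: 5 3-[4-(benzyloxy)phenyl]-1-(2,4,6-trimethoxyphenyl)prop-2-yn-1-one
Conditions: activated MnO2 (excess), CH2Cl2, rt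
Reagents that add atoms: none
Why: neutral heterogeneous MnO2 oxidation of a benzylic-propargylic alcohol, which avoids acid ionisation of this very electron-rich carbinol.

Step 3
Reactants: 5 ynone
Product: 6 2-[4-(benzyloxy)phenyl]-3-iodo-5,7-dimethoxy-4H-chromen-4-one
Conditions: ICl (1.2 equiv), CH2Cl2, −78 °C; aq. Na2S2O3 quench
Reagents that add atoms: iodine monochloride, ClI
Why: electrophilic iodocyclisation of a 2-methoxyaryl ynone, in which an ortho-methoxy oxygen attacks 6-endo-dig at the iodonium-activated alkyne carbon that the 4-alkoxyphenyl group stabilises, chloride then removes the methyl group, and the two ortho-OMe groups are equivalent so only one chromone can form.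

Step 4
Reactants: 7 (5-bromo-2-hydroxyphenyl)boronic acid
Product: 8 [2-(benzyloxy)-5-bromophenyl]boronic acid
Conditions: BnBr (1.1 equiv), K2CO3, DMF, rt
Reagents that add atoms: benzyl bromide, BrCc1ccccc1
Why: Williamson etherification of the only phenoxide present, with the C–B and C–Br bonds inert under these conditions.

Step 5
Reactants: 6 3-iodoflavone; 8 [2-(benzyloxy)-5-bromophenyl]boronic acid
Product: 9 2-[4-(benzyloxy)phenyl]-3-[2-(benzyloxy)-5-bromophenyl]-5,7-dimethoxy-4H-chromen-4-one
Conditions: 8 (1.05 equiv), Pd(PPh3)4 (5 mol %), 2 M aq. Na2CO3, DME, 80 °C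
Reagents that add atoms: none
Why: Suzuki–Miyaura coupling in which zerovalent palladium inserts into the alpha-iodoenone C–I bond far faster than into the electron-rich C–Br bond para to the benzyloxy group, so the bromide is kept for step 8.

Step 6
Reactants: 10 2,4,6-trihydroxyacetophenone
Product: 11 1-[2,4-bis(benzyloxy)-6-hydroxyphenyl]ethan-1-one
Conditions: BnBr (2.05 equiv), K2CO3, DMF, rt
Reagents that add atoms: benzyl bromide, BrCc1ccccc1
Why: Williamson etherification that should stop after two alkylations, because the remaining ortho-OH is chelated to the acetyl C=O and is the least nucleophilic oxygen.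

Step 7
Reactants: 11 1-[2,4-bis(benzyloxy)-6-hydroxyphenyl]ethan-1-one
Product: 12 2-acetyl-3,5-bis(benzyloxy)phenyl formate
Conditions: HCO2H/Ac2O (premixed, 60 °C, 1 h); then 11, NaOAc, THF, 0 °C → rt; used after crystallisation, no chromatography
Reagents that add atoms: formic acid, O=CO (transferred as its mixed anhydride with acetic acid)
Why: O-formylation with a mixed anhydride, whose formyl carbon is the more electrophilic acyl centre, under a base too weak to trigger loss of CO from the product.

Step 8
Reactants: 9 aryl bromide (fragment 1); 12 2-acetyl-3,5-bis(benzyloxy)phenyl formate (fragment 2)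
Product: 16 2-[4-(benzyloxy)phenyl]-3-{2-(benzyloxy)-5-[5,7-bis(benzyloxy)-4-oxo-4H-chromen-2-yl]phenyl}-5,7-dimethoxy-4H-chromen-4-one, via phenol 11 (not isolated), via carbon monoxide 13 (not isolated), via aryl ester 14 (not isolated), via diketone 15 (not isolated)
Conditions: 12 (1.8 equiv), Pd(OAc)2 (5 mol %), Xantphos (10 mol %), Et3N (2.5 equiv), PhMe/MeCN, sealed tube, 90 °C; then DBU (4 equiv), 110 °C, same vessel
Reagents that add atoms: none
Why: Proposed new method: Et3N removes the formyl proton of 12, which breaks down in the closed tube into CO 13 and phenol 11, while zerovalent palladium/Xantphos inserts into the only C–Br bond of 9 (C1 of ring F); CO insertion there makes the C1(ring F)–C2(ring E) bond, and the phenol traps the aroylpalladium species as the O1 ester 14. This ester is a temporary bridge that holds C2 within a six-membered transition state of the acetyl CH3, so DBU enolisation triggers the Baker–Venkataraman O-to-C acyl shift (C2–C3 bond) to diketone 15. Ring E then closes by 6-exo-trig addition of the released O1 phenol to the C2 carbonyl and loss of water, driven by formation of the conjugated pyrone, and no stereocentre is created. The closest known reaction types are the palladium-catalysed aryloxycarbonylation of aryl bromides with aryl formates as CO source and the palladium/DBU carbonylative flavone synthesis from aryl bromides, CO gas and 2-hydroxyacetophenones; they are merged here by letting one 2-acetylaryl formate deliver CO, the O-nucleophile and the enolate. The selectivities needed are CO release before enolisation, acylation over direct arylation, and single over double aroylation: Et3N is too weak to enolise the acetyl group, so the formyl group should not shift onto its own CH3; acylpalladium formation under CO outruns enolate arylation, and direct C-acylation would lead to the same 15; and the excess of 12 keeps the aroyl donor limiting, so C3 is not aroylated twice. Ring C of 9 has no enolisable CH and a fully substituted C2, and benzyl and methyl ethers are inert to DBU, so fragment 1 remains a spectator.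

Step 9
Reactants: 16 fully protected biflavone
Product: 17 5-hydroxy-3-[5-(5,7-dihydroxy-4-oxo-4H-chromen-2-yl)-2-hydroxyphenyl]-2-(4-hydroxyphenyl)-7-methoxy-4H-chromen-4-one (CNP0284832.0)
Conditions: BCl3 (1 M in CH2Cl2, 15 equiv), pentamethylbenzene (12 equiv), CH2Cl2, −78 → 0 °C, then rt; aqueous work-up
Reagents that add atoms: none
Why: Lewis-acid debenzylation with a cation scavenger removes the four benzyl groups, chelation of boron between C4=O and the peri 5-OMe of ring A cleaves that methyl ether alone, and the unchelated 7-OMe should survive BCl3 at room temperature.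

**Compound list**
1 | 1-(benzyloxy)-4-ethynylbenzene | C#Cc1ccc(OCc2ccccc2)cc1 | starting material
2 | 2,4,6-trimethoxybenzaldehyde | COc1cc(OC)c(C=O)c(OC)c1 | starting material
3 | lithium [4-(benzyloxy)phenyl]acetylide | [Li]C#Cc1ccc(OCc2ccccc2)cc1 | intermediate
4 | racemic 3-[4-(benzyloxy)phenyl]-1-(2,4,6-trimethoxyphenyl)prop-2-yn-1-ol | COc1cc(OC)c(C(O)C#Cc2ccc(OCc3ccccc3)cc2)c(OC)c1 | intermediate
5 | 3-[4-(benzyloxy)phenyl]-1-(2,4,6-trimethoxyphenyl)prop-2-yn-1-one | COc1cc(OC)c(C(=O)C#Cc2ccc(OCc3ccccc3)cc2)c(OC)c1 | intermediate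
6 | 2-[4-(benzyloxy)phenyl]-3-iodo-5,7-dimethoxy-4H-chromen-4-one | COc1cc(OC)c2c(=O)c(I)c(-c3ccc(OCc4ccccc4)cc3)oc2c1 | intermediate
7 | (5-bromo-2-hydroxyphenyl)boronic acid | OB(O)c1cc(Br)ccc1O | starting material
8 | [2-(benzyloxy)-5-bromophenyl]boronic acid | OB(O)c1cc(Br)ccc1OCc1ccccc1 | intermediate
9 | 2-[4-(benzyloxy)phenyl]-3-[2-(benzyloxy)-5-bromophenyl]-5,7-dimethoxy-4H-chromen-4-one | COc1cc(OC)c2c(=O)c(-c3cc(Br)ccc3OCc3ccccc3)c(-c3ccc(OCc4ccccc4)cc3)oc2c1 | intermediate
10 | 2,4,6-trihydroxyacetophenone | CC(=O)c1c(O)cc(O)cc1O | starting material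
11 | 1-[2,4-bis(benzyloxy)-6-hydroxyphenyl]ethan-1-one | CC(=O)c1c(O)cc(OCc2ccccc2)cc1OCc1ccccc1 | intermediate
12 | 2-acetyl-3,5-bis(benzyloxy)phenyl formate | CC(=O)c1c(OC=O)cc(OCc2ccccc2)cc1OCc1ccccc1 | intermediate
13 | carbon monoxide | [C-]#[O+] | intermediate
14 | 2-acetyl-3,5-bis(benzyloxy)phenyl 4-(benzyloxy)-3-{2-[4-(benzyloxy)phenyl]-5,7-dimethoxy-4-oxo-4H-chromen-3-yl}benzoate | COc1cc(OC)c2c(=O)c(-c3cc(C(=O)Oc4cc(OCc5ccccc5)cc(OCc5ccccc5)c4C(C)=O)ccc3OCc3ccccc3)c(-c3ccc(OCc4ccccc4)cc3)oc2c1 | intermediate
15 | 1-[2,4-bis(benzyloxy)-6-hydroxyphenyl]-3-(4-(benzyloxy)-3-{2-[4-(benzyloxy)phenyl]-5,7-dimethoxy-4-oxo-4H-chromen-3-yl}phenyl)propane-1,3-dione | COc1cc(OC)c2c(=O)c(-c3cc(C(=O)CC(=O)c4c(O)cc(OCc5ccccc5)cc4OCc4ccccc4)ccc3OCc3ccccc3)c(-c3ccc(OCc4ccccc4)cc3)oc2c1 | intermediate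
16 | 2-[4-(benzyloxy)phenyl]-3-{2-(benzyloxy)-5-[5,7-bis(benzyloxy)-4-oxo-4H-chromen-2-yl]phenyl}-5,7-dimethoxy-4H-chromen-4-one | COc1cc(OC)c2c(=O)c(-c3cc(-c4cc(=O)c5c(OCc6ccccc6)cc(OCc6ccccc6)cc5o4)ccc3OCc3ccccc3)c(-c3ccc(OCc4ccccc4)cc3)oc2c1 | intermediate
17 | 5-hydroxy-3-[5-(5,7-dihydroxy-4-oxo-4H-chromen-2-yl)-2-hydroxyphenyl]-2-(4-hydroxyphenyl)-7-methoxy-4H-chromen-4-one (CNP0284832.0) | COc1cc(O)c2c(=O)c(-c3cc(-c4cc(=O)c5c(O)cc(O)cc5o4)ccc3O)c(-c3ccc(O)cc3)oc2c1 | target

**Step count**
Total step count: 9.
Longest linear sequence: 6 (steps 1, 2, 3, 5, 8, 9).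

**Steps most likely to fail**

1. Step 8.
   - What may go wrong: CO may be released out of step with oxidative addition. The chelated phenol may trap the aroylpalladium species too slowly, so that hydrolysis or reduction of the C–Br bond takes over. Base may shift the formyl group onto the neighbouring acetyl carbon. The sequence may stall before the cyclodehydration.
   - Fallback (known chemistry, same bond, but ring E is made first and its C2–H is arylated): setting out from 9, Miyaura borylation (B2pin2, PdCl2(dppf), KOAc, dioxane, 90 °C) should give the fragment 1 pinacol boronate F1. Setting out from 11, condensation with DMF dimethyl acetal (PhMe, 90 °C) should give the enaminone F2, which aqueous HCl in CH2Cl2 closes to 5,7-bis(benzyloxy)chromone F3. Oxidative boron-Heck coupling of F1 with F3 under divalent palladium (Pd(O2CCF3)2, 5-nitro-1,10-phenanthroline, O2, DMSO, 100 °C) places the aryl group on C2 of ring E. The route is rejoined at 16.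

2. Step 5.
   - What may go wrong: transmetalation at the hindered C3 position may be slow enough that protodeboronation of the ortho-alkoxy boronic acid wins. Once the iodide runs low, loss of halogen discrimination would lead to oligomerisation through the C–Br bond.
   - Fallback (polarity of the coupling reversed): setting out from 6, LiCl-promoted zinc insertion (Zn dust, LiCl, THF, rt) should give the chromon-3-ylzinc iodide F4. Commercial 4-bromo-2-iodophenol is benzylated (BnBr, K2CO3, DMF) to 1-(benzyloxy)-4-bromo-2-iodobenzene F5. Negishi coupling of F4 with F5 (Pd(OAc)2, SPhos, THF, 40 °C) should take place at the C–I bond only. The route is rejoined at 9.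

3. Step 9.
   - What may go wrong: the five cleavages may run at different rates, so the reaction may stop at partly protected stages. Benzyl cations may be captured by the phloroglucinol-type ring D. Prolonged warming may start to erode the 7-OMe.
   - Fallback (two orthogonal operations instead of one): setting out from 16, hydrogenolysis (H2, Pd/C, THF/MeOH, rt) should give the tetraphenol dimethyl ether F6. Chelation-controlled demethylation (AlCl3, MeCN, 60 °C) then removes only the 5-OMe next to C4=O. The route is rejoined at 17.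

**Further compounds**
F1 | step 8 | fragment 1 pinacol boronate: 2-[4-(benzyloxy)phenyl]-3-[2-(benzyloxy)-5-(4,4,5,5-tetramethyl-1,3,2-dioxaborolan-2-yl)phenyl]-5,7-dimethoxy-4H-chromen-4-one | COc1cc(OC)c2c(=O)c(-c3cc(B4OC(C)(C)C(C)(C)O4)ccc3OCc3ccccc3)c(-c3ccc(OCc4ccccc4)cc3)oc2c1
F2 | step 8 | enaminone: (E)-1-[2,4-bis(benzyloxy)-6-hydroxyphenyl]-3-(dimethylamino)prop-2-en-1-one | CN(C)/C=C/C(=O)c1c(O)cc(OCc2ccccc2)cc1OCc1ccccc1
F3 | step 8 | 5,7-bis(benzyloxy)chromone: 5,7-bis(benzyloxy)-4H-chromen-4-one | O=c1ccoc2cc(OCc3ccccc3)cc(OCc3ccccc3)c12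
F4 | step 5 | chromon-3-ylzinc iodide: {2-[4-(benzyloxy)phenyl]-5,7-dimethoxy-4-oxo-4H-chromen-3-yl}zinc iodide | COc1cc(OC)c2c(=O)c([Zn]I)c(-c3ccc(OCc4ccccc4)cc3)oc2c1
F5 | step 5 | 1-(benzyloxy)-4-bromo-2-iodobenzene | Brc1ccc(OCc2ccccc2)c(I)c1
F6 | step 9 | tetraphenol dimethyl ether: 3-[5-(5,7-dihydroxy-4-oxo-4H-chromen-2-yl)-2-hydroxyphenyl]-2-(4-hydroxyphenyl)-5,7-dimethoxy-4H-chromen-4-one | COc1cc(OC)c2c(=O)c(-c3cc(-c4cc(=O)c5c(O)cc(O)cc5o4)ccc3O)c(-c3ccc(O)cc3)oc2c1
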